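1. In a one-step world the target climbs as starting material meets free catalyst. The decision for the next run is what to do with the flask called larch at 10 h: charge more catalyst, charge more reagent, or wait.

| flask | starting material | second substrate | reagent | capture agent | protic impurity | free catalyst | remark | time |
|---|---|---|---|---|---|---|---|---|
| larch | 0.10 M | 2 equiv | 1.1 equiv | 2 mM | 0.030 M | 0.34 mol% | the very flask that is asked about, followed so far |  |
| ash | 0.067 M | 2 equiv | 1.1 equiv | 2 mM | 0.030 M | 0.34 mol% | run made earlier |  |
| flask | 0.10 M | 2.00 equiv | 1.10 equiv | 2.00 mM | 0.0300 M | 0.34 mol% |  | 10 h |

- larch (time / h: target / %): 0.833: 29; 2.50: 52; 5.00: 62; 8.00: 71; 10.0: 70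
- ash (time / h: target / %): 0.333: 9; 1.00: 24; 2.00: 34; 3.00: 42; 4.00: 47

(readings scatter by 1.5 percentage points)

- removed target is counted in
- additions bring no volume worth counting

- zeta: at 10 h take out 90 % of the target then present, then wait 5.0 h
- gamma: at 10 h add free catalyst, 50.0 % of the amount charged, then wait 5.0 h
- theta: at 10 h add reagent, 50.0 % of the amount charged, then wait 5.0 h
- eta: change nothing and wait 5.0 h more

- target, in percent of the starting material first charged, at 10 h
- what to do for the largest gain in target; "none" if nothing gains more than 2 percentage points (zeta / gamma / theta / eta / none)
- target present, with what was taken out counted in, in percent of the starting material first charged, after gamma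
- target present, with what was taken out counted in, in percent of the starting material first charged, after theta

2. Larch reads 62 % target after 5.00 h, which gives 0.968 as the natural logarithm of the charge over the part of it not yet target; I call this the reach. In the one-step picture the reach adds up catalyst at work over time.

3. By 10.0 h the larch reading gives a reach of 1.20. The second stretch therefore adds about a quarter of what the first added, so I read the catalyst as largely out of work.

4. The ash run has 0.067 M of starting material at the same mol%, so it has proportionally less catalyst, with the same [capture agent]. Its reach at 4.00 h is 0.635. Scaled up by the ratio of charges, that becomes 0.948, which lies between the larch readings of 0.734 at 2.50 h and 0.968 at 5.00 h. So I take the reach at a given time as proportional to the charge, which between these two runs moves [free catalyst], [reagent] and [second substrate] together, and for the next step I assume that the catalyst is the part that counts.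

5. Fresh catalyst is a correction to larch, which already reads 70 % target, so I reckon the correction by itself. Half a charge over 5.0 h should add a reach of 0.484, which acts on the part not yet target and gains 12 percentage points. That puts me near 81.5 %, so I would add catalyst.

6. The forecast gives 71 % now, chooses gamma, and puts catalyst at 78.5 % and reagent at 72 %. Its ground for larch is “because the catalyst is dead, not because reagent has run out”. My figure for catalyst stands above its figure.

7. The flask gives 71.1 %, and the best choice is gamma, with 80.4 % after catalyst, a gain of 9.3 points. Reagent gives 75.7 %.

    starting material + free catalyst ⇌ catalyst intermediate A (K = 6.40 L mol⁻¹, k = 4100 L mol⁻¹ h⁻¹)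
    reagent + catalyst intermediate A → free catalyst + target (k = 11000 L mol⁻¹ h⁻¹)
    second substrate + free catalyst ⇌ catalyst intermediate B (K = 3.20 L mol⁻¹, k = 840 L mol⁻¹ h⁻¹)
    reagent + catalyst intermediate B → free catalyst + second product (k = 290 L mol⁻¹ h⁻¹)
    catalyst intermediate A + capture agent → trapped intermediate (k = 1600 L mol⁻¹ h⁻¹)
    starting material + protic impurity → quenched substrate (k = 0.730 L mol⁻¹ h⁻¹)

Over the further 5.0 h, adding catalyst raises the reach of this flask by 0.388, against the 0.484 I reckoned. The neighbour charged with 0.060 M reaches 52.6 % in the same time as the flask, and its reach over the flask's is 0.601, beside a charge ratio of 0.600. In the flask at 10.0 h, catalyst intermediate A goes on with reagent 130 times faster than with capture agent. Even so, the trapped intermediate, the off-cycle form, holds 88.0 % of the catalyst by then.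

(The numbers in the tables are calculated for an exercise; the scatter is artificial.)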